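A plateau reached with solid substrate still in the flask looks like an equilibrium, and that trap opened a short meeting on the red run, which is also the flask asked about.

| flask | solid substrate | free enzyme | temperature | remark | time |
|---|---|---|---|---|---|
| red | 38 mM | 3.8 µM | 25 °C | the very flask that is asked about, followed so far |  |
| flask | 38 mM | 3.8 µM | 25 °C |  | 4.0 h |

red run (percent of the solid substrate charged)

| time / min | product / % | solid substrate / % |
|---|---|---|
| 20.0 | 29.4 | 69.3 |
| 30.0 | 38.2 | 60.5 |
| 40.0 | 44.2 | 53.8 |
| 60.0 | 48.3 | 48.6 |
| 90.0 | 49.8 | 48.0 |
| 150 | 49.4 | 46.5 |
| 240 | 49.7 | 47.2 |

(standard deviation of a reading: 0.3 percentage points)

- solid, in amounts per volume of the solution: solid substrate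
- removed product is counted in
- the earlier runs were read with a standard deviation of 0.3 percentage points
- what may be going on: free enzyme -> unfolded enzyme; starting material + free enzyme -> product + free enzyme; solid substrate <-> starting material
- at the start none of the solid substrate is in solution
- the earlier runs do not show what temperature does; that part of a forecast is a guess
- additions bring no volume worth counting

- north-east: change nothing and wait 4.0 h more
- north: at 4.0 h take out 90% of the product then present, then wait 4.0 h
- south-west: at 4.0 h add free enzyme, 100% of the amount charged, then wait 4.0 h
- west: at 4.0 h raise the temperature by 10 K, then wait 4.0 h

- product, in percent of the solid substrate first charged, at 4.0 h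
- the option that brings most further product ("none" if no option brings more than 2 percentage points) (north-east / north / south-west / west / none)
- product present, with what was taken out counted in, in percent of the solid substrate first charged, after north
- product present, with what was taken out counted in, in percent of the solid substrate first charged, after south-west

The analyst reported that in the red run, from 90.0 min on, product stood at a mean of 49.6% of the charge, while 47.2% of the charge was still solid. The kineticist objected to any equilibrium reading: the step to product is written one-way, so a halt beside that reservoir means the free enzyme has unfolded.

The process chemist then closed the balance on the red run. The dissolved share, which is the charge minus product and solid, came to 1.30% at 20.0 min and 3.10% at 240 min, far less than the solid. Between 20.0 min and 30.0 min solid fell by 8.8 percentage points and product rose by 8.8 points, so what dissolved went on to react.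

She proposed not to follow that dissolved share, which rose between those two readings, and to freeze instead the amount of product that one dose of free enzyme gives while solid is present. The meeting adopted the dose yield, the fraction of the charge that one dose of free enzyme converts before unfolding, as long as solid remains.

Product did not move between 90.0 min and 240 min, so the meeting expected 49.6% now and nothing from north-east, north or west, though heating stayed a guess. A second dose finds 50.4% of the charge unconverted, slightly more than one dose yield, so my reckoning for south-west is 99.2%.

The forecast said “Fresh enzyme is the only real lever.” and gave 49.7% now, south-west as best, 49.7% after north and, below my figure, 86% after south-west.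

The flask gives 49.8% now and 49.8% after north. South-west brings 50 points further, for 99.5%, while north-east, north and west each bring 0 points.

    free enzyme → unfolded enzyme (k = 0.00130 /s, Ea = 282 kJ/mol)
    starting material + free enzyme → product + free enzyme, rate k2*[starting material]*[free enzyme]/(1 + ([starting material]/Km2) + ([starting material]/Ksi2)^2) (0.110 M, 23.0 mM, k = 17000 /M/s, Ea = 36.0 kJ/mol)
    solid substrate ⇌ starting material, rate k3*(cs3 - [starting material]) while solid is left; crystals form when [starting material] > cs3 (solubility = 1.20 mM, k = 0.0110 /s)
    (constants at 25 °C)

Two dose yields make 99.2% beside the 99.5% of this flask, although the second dose began with 47.0% of the charge solid. The low solubility of starting material is what holds a dose to that yield: in the simulated run without it, product at 4.0 h goes from 49.8% to 100%. In the neighbour flask charged with the smaller 15 mM, one dose yield equals 126% of its charge, and that flask reaches >99.9%, with 0.030% of its charge left unconverted.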